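Read the slope first.

| flask | free monomer | initiator | temperature | remark | time |
|---|---|---|---|---|---|
| ash | 28 mM | 0.2 mol% | 45 °C | run made earlier |  |
| elm | 44 mM | 0.2 mol% | 65 °C | run made earlier |  |
| Wednesday's | 20 mM | 0.2 mol% | 80 °C |  | 6.0 min |
| Thursday's | 20 mM | 0.2 mol% | 50 °C |  | 6.0 min |
| Monday's | 20 mM | 0.2 mol% | 65 °C |  | 6.0 min |

| run | time / min | monomer in chains / % | free monomer / % |
|---|---|---|---|
| ash | 2.50 | 1 | 101 |
| ash | 5.00 | 2 | 98 |
| ash | 12.0 | 5 | 92 |
| ash | 30.0 | 15 | 82 |
| elm | 3.00 | 5 | 93 |
| elm | 5.00 | 12 | 87 |
| elm | 8.00 | 19 | 80 |
| elm | 10.0 | 25 | 74 |

(readings scatter by 2 percentage points)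

- amounts and yields of monomer in chains count idle complex too
- what may be going on: free monomer + initiator -> living end + monomer in chains; free monomer + living end -> monomer in chains + living end; initiator + monomer in chains <-> idle complex

1. the flask that comes out highest in amount of monomer in chains, in percent of the free monomer charged, or "all alike" when all lie within 1.5 percentage points (Wednesday's / Thursday's / Monday's / all alike)
2. monomer in chains at the end, in percent of the free monomer charged, Wednesday's
3. monomer in chains at the end, in percent of the free monomer charged, Thursday's
4. monomer in chains at the end, in percent of the free monomer charged, Monday's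

Follow the natural log of the free monomer fraction against time. Once living ends are up, it falls steadily, and that pace is the late slope, a pseudo-first-order constant. Elm's first and last readings give 0.0326 min⁻¹, and ash's last two give 0.00639 min⁻¹; both carry the scatter. Living ends come from initiator, so scale each slope with the initiator charged. Per unit of initiator, elm at 65 °C reads a factor 3.25 above ash at 45 °C.

Carry Monday's late slope, elm's scaled to Monday's charge at the same temperature: 0.0148 min⁻¹. Spreading the factor evenly over the degrees gives Wednesday's 0.0359 min⁻¹ and Thursday's 0.00613 min⁻¹.

Now solve two extremes. If living ends stood ready from the first moment, the full slope would run for 6.0 min. If they climbed steadily from none to full strength at the end, the average slope would be half of that. The real flask starts from none, and its ends should climb fastest early, while initiator stands near its charge, so I place it between the two. My brackets are Wednesday's 10.2% to 19.4%, Monday's 4.35% to 8.52%, and Thursday's 1.82% to 3.61%. Wednesday's bracket stands clear above the others, so expect it highest.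

The forecast names Wednesday's, with 14% (8% to 21%) for Wednesday's, 2% (0.8% to 4%) for Thursday's and 6% (3.5% to 9%) for Monday's, noting “so rates fall and the lag lengthens”. These figures and ranges are its own and differ from my brackets.

The flasks give 17.7% for Wednesday's, 2.56% for Thursday's and 7.35% for Monday's, so Wednesday's is highest, and the forecast held.

    free monomer + initiator → living end + monomer in chains (k = 0.990 M⁻¹ s⁻¹, Ea = 41.0 kJ mol⁻¹)
    free monomer + living end → monomer in chains + living end, rate k2*[living end]*[free monomer] (k = 19.0 M⁻¹ s⁻¹, Ea = 45.0 kJ mol⁻¹)
    initiator + monomer in chains ⇌ idle complex, settled at all times (K = 3200 M⁻¹, ΔH = −50.0 kJ mol⁻¹)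
    (constants at 80 °C)

At 6.00 min in Thursday's flask, initiator's half-life by the initiating step is 2.2 min, about a third of the run, while free monomer's half-life by chain growth is far longer at 120 min. Thursday's idle complex, 0.0865% of the free monomer charged, is hardly any of the 2.56% yield that counts it. Now take Thursday's recipe at 75 °C: Monday's 0.0148 min⁻¹ becomes 0.0268 min⁻¹, bracketing 7.73% to 14.9%. That flask gives 13.5%.

All runs were generated by integration from invented constants; scatter was added.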